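**Plan**
- Retrosynthesis: the two O–Si bonds are cut first. The C2=C3 bond of the benzofuran is traced to a 2,3-dihydrobenzofuran-3-carboxylic acid (C3–CO2H lost as CO2). The C3–C3a bond of that ring is then cut by a retro-Wolff step, which leads to a 3-diazoflavanone.
- Enabling feature: the furan ring (O1, C2, C3, C3a, C7a) is the pyranone ring of a 6-prenyl-7-oxyflavanone without its carbonyl carbon C4. O1–C2 and C2–C1' already exist there, so only ring-A carbon C4a has to move from C4 to C3.
- The diazoflavanone is cut at C3=N2 (deacylative diazo transfer). It is then cut at O1–C2 and C2–C3 (oxa-Michael/Knoevenagel) into a ring-A 1,3-diketone and a ring-B chromene aldehyde.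
- Forward: ring A is brominated, prenylated, silylated and C-benzoylated. The 2H-pyran on ring B closes by a propargyl Claisen cascade. The pyranone closes when the halves are joined, contracts to the dihydrofuran and is aromatised.
- Stereochemistry: the target is achiral. C2 and C3 exist only transiently, are racemic, and are erased by the decarboxylative desaturation.

Key step: step 10

Assumption: kanzonol V has no stereocentre and no stereogenic double bond, so there is no enantiomer to select. All sp3 intermediates are carried as racemates.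

Step 1
Reactants: 1 2',4'-dihydroxyacetophenone
Product: 2 5'-bromo-2',4'-dihydroxyacetophenone
Conditions: NBS (1.0 equiv), MeCN, 0 °C → rt
Reagents that add atoms: N-bromosuccinimide, O=C1CCC(=O)N1Br
Why: Electrophilic aromatic bromination; C5' is para to the chelated 2'-OH and ortho to the 4'-OH, while the equally activated C3' is crowded between two oxygens, so one equivalent of NBS should brominate C5'.

Step 2
Reactants: 2 5'-bromo-2',4'-dihydroxyacetophenone; 3 prenylboronic acid pinacol ester
Product: 4 2',4'-dihydroxy-5'-(3-methylbut-2-enyl)acetophenone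
Conditions: Pd-PEPPSI-IPent (3 mol %), aq KOH (5 equiv), THF, 70 °C
Reagents that add atoms: none
Why: Suzuki–Miyaura allyl–aryl coupling; the bulky NHC ligand should direct C–C bond formation to the unsubstituted terminus of the prenyl–palladium species (linear, not reverse prenyl), and the phenols pass through as phenoxides in the aqueous base.

Step 3
Reactants: 4 2',4'-dihydroxy-5'-(3-methylbut-2-enyl)acetophenone
Product: 5 1-[2-hydroxy-5-(3-methylbut-2-enyl)-4-(triisopropylsilyloxy)phenyl]ethanone
Conditions: TIPSCl (1.05 equiv), imidazole, CH2Cl2, 0 °C → rt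
Reagents that add atoms: triisopropylsilyl chloride, CC(C)[Si](Cl)(C(C)C)C(C)C
Why: Chemoselective O-silylation; the 2'-OH is hydrogen-bonded to the ketone and stays free, and TIPS is preferred to TBS because the aryl silyl ethers must later survive lithium amide, amine bases and ester hydrolysis.

Step 4
Reactants: 5 1-[2-hydroxy-5-(3-methylbut-2-enyl)-4-(triisopropylsilyloxy)phenyl]ethanone
Product: 6 1-[2-hydroxy-5-(3-methylbut-2-enyl)-4-(triisopropylsilyloxy)phenyl]-3-phenylpropane-1,3-dione
Conditions: LiHMDS (3.2 equiv), THF, −78 → −10 °C; BzCl (1.05 equiv), −78 °C → rt; cold dil. aq HCl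
Reagents that add atoms: benzoyl chloride, O=C(Cl)c1ccccc1
Why: Direct C-acylation of the lithium phenoxide–enolate dianion (the one-flask equivalent of a Baker–Venkataraman rearrangement); the third equivalent of base takes up the acidic diketone as it forms, and the benzoyl group is the activating group that step 9 expels.

Step 5
Reactants: 7 2,4-dihydroxybenzaldehyde
Product: 8 2-hydroxy-4-(triisopropylsilyloxy)benzaldehyde
Conditions: TIPSCl (1.05 equiv), imidazole, CH2Cl2, 0 °C
Reagents that add atoms: triisopropylsilyl chloride, CC(C)[Si](Cl)(C(C)C)C(C)C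
Why: Chemoselective O-silylation of the more acidic, non-chelated 4-OH, while the 2-OH stays bound to the formyl oxygen.

Step 6
Reactants: 8 2-hydroxy-4-(triisopropylsilyloxy)benzaldehyde; 9 3-chloro-3-methylbut-1-yne
Product: 10 2-(2-methylbut-3-yn-2-yloxy)-4-(triisopropylsilyloxy)benzaldehyde
Conditions: CuCl2·2H2O (1 mol %), DBU (1.5 equiv), MeCN, 0 °C → rt
Reagents that add atoms: none
Why: Copper-catalysed O-propargylation of a phenol with a tertiary propargyl chloride; with O4 blocked the ether can form only on O2, which puts the pyran oxygen next to the formyl-bearing carbon as the target requires (the unprotected dihydroxyaldehyde would lead to the isomeric 6-formylchromene).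

Step 7
Reactants: 10 2-(2-methylbut-3-yn-2-yloxy)-4-(triisopropylsilyloxy)benzaldehyde
Product: 12 2,2-dimethyl-5-(triisopropylsilyloxy)-2H-chromene-8-carbaldehyde, via ortho-allenylphenol 11 (not isolated)
Conditions: PhNEt2, 190 °C
Reagents that add atoms: none
Why: Aromatic propargyl Claisen rearrangement to the only free ortho position C3, tautomerisation to 11, 1,5-hydrogen shift and oxa-6π electrocyclisation, which is the standard cascade from aryl 1,1-dimethylpropargyl ethers to 2,2-dimethyl-2H-chromenes.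

Step 8
Reactants: 6 1-[2-hydroxy-5-(3-methylbut-2-enyl)-4-(triisopropylsilyloxy)phenyl]-3-phenylpropane-1,3-dione; 12 2,2-dimethyl-5-(triisopropylsilyloxy)-2H-chromene-8-carbaldehyde
Product: 14 rac-3-benzoyl-2-[2,2-dimethyl-5-(triisopropylsilyloxy)-2H-chromen-8-yl]-6-(3-methylbut-2-enyl)-7-(triisopropylsilyloxy)chroman-4-one, via alkylidene diketone 13 (not isolated)
Conditions: piperidine (20 mol %), AcOH (20 mol %), 4 Å MS, toluene, 80 °C
Reagents that add atoms: none
Why: Knoevenagel condensation followed in the same flask by 6-endo-trig oxa-Michael addition of the 2'-phenol, the classical entry to 3-aroylflavanones; because C3–H now belongs to a 1,3-diketone the closed form is no longer disfavoured against the ring-opened phenoxide, and C2 and C3 arise racemic (trans expected by equilibration) and are not retained in the target.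

Step 9
Reactants: 14 rac-3-benzoyl-2-[2,2-dimethyl-5-(triisopropylsilyloxy)-2H-chromen-8-yl]-6-(3-methylbut-2-enyl)-7-(triisopropylsilyloxy)chroman-4-one
Product: 15 rac-3-diazo-2-[2,2-dimethyl-5-(triisopropylsilyloxy)-2H-chromen-8-yl]-6-(3-methylbut-2-enyl)-7-(triisopropylsilyloxy)chroman-4-one
Conditions: 4-O2NC6H4SO2N3 (1.5 equiv), DBU (2 equiv), CH2Cl2, 0 °C → rt
Reagents that add atoms: 4-nitrobenzenesulfonyl azide, [N-]=[N+]=NS(=O)(=O)c1ccc(cc1)[N+](=O)[O-]
Why: Deacylative (debenzoylative) Regitz diazo transfer; the stabilised enolate attacks the terminal azide nitrogen and the sulfonamide nitrogen then removes the more electrophilic exocyclic benzoyl group rather than the donor-deactivated ring carbonyl C4, so the diazo group reaches C3 without an unstabilised flavanone enolate and without any phosphine.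

Step 10
Reactants: 15 rac-3-diazo-2-[2,2-dimethyl-5-(triisopropylsilyloxy)-2H-chromen-8-yl]-6-(3-methylbut-2-enyl)-7-(triisopropylsilyloxy)chroman-4-one
Product: 17 methyl rac-2-[2,2-dimethyl-5-(triisopropylsilyloxy)-2H-chromen-8-yl]-5-(3-methylbut-2-enyl)-6-(triisopropylsilyloxy)-2,3-dihydrobenzofuran-3-carboxylate (cis/trans mixture), via ring-contracted ketene 16 (not isolated)
Conditions: hν (405 nm LED), MeOH–THF (1:1), degassed, 0–10 °C
Reagents that add atoms: methanol, CO
Why: Excitation of the long-wavelength band of the diazoketone expels N2 while the C4–C4a bond, held anti-periplanar to the departing nitrogen, shifts from C4 to C3, so C3–C3a forms, the pyranone contracts to ketene 16 and methanol captures it as ester 17. The closest known reaction type is the photochemical Wolff ring contraction of cyclic α-diazoketones such as 2-diazo-1-tetralones and 3-diazochroman-4-ones. The dihydrofuran ring (O1, C2, C3, C3a, C7a) arises by a 1,2-aryl shift, a six-to-five contraction, and not by cyclisation of an open chain. C3 is the only new stereocentre; it is set relative to racemic C2 when the ketene–methanol enol is protonated, probably anti to the C2 aryl group, and the outcome does not matter because step 12 removes both centres. The step needs aryl migration to outrun the 1,2-hydride shift from C2 and O–H insertion of a free carbene, and the ring-enforced s-Z geometry (concerted nitrogen loss) together with the donor-substituted, electron-rich migrating carbon C4a should secure this. Violet light is absorbed only by the diazoketone, so the UV-absorbing 2H-chromene is not opened to its o-quinone methide in methanol and the prenyl group is untouched.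

Step 11
Reactants: 17 methyl rac-2-[2,2-dimethyl-5-(triisopropylsilyloxy)-2H-chromen-8-yl]-5-(3-methylbut-2-enyl)-6-(triisopropylsilyloxy)-2,3-dihydrobenzofuran-3-carboxylate
Product: 19 rac-2-[2,2-dimethyl-5-(triisopropylsilyloxy)-2H-chromen-8-yl]-5-(3-methylbut-2-enyl)-6-(triisopropylsilyloxy)-2,3-dihydrobenzofuran-3-carboxylic acid, via trimethylstannyl ester 18 (not isolated)
Conditions: Me3SnOH (6 equiv), ClCH2CH2Cl, 75 °C; then dil. aq HCl wash
Reagents that add atoms: trimethyltin hydroxide, C[Sn](C)(C)O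
Why: Neutral tin-hydroxide ester hydrolysis; it avoids the C3 enolate that would expel the O1 phenoxide (E1cB ring opening) under hydroxide conditions, and it should leave the aryl TIPS ethers intact.

Step 12
Reactants: 19 rac-2-[2,2-dimethyl-5-(triisopropylsilyloxy)-2H-chromen-8-yl]-5-(3-methylbut-2-enyl)-6-(triisopropylsilyloxy)-2,3-dihydrobenzofuran-3-carboxylic acid
Product: 20 2-[2,2-dimethyl-5-(triisopropylsilyloxy)-2H-chromen-8-yl]-5-(3-methylbut-2-enyl)-6-(triisopropylsilyloxy)benzofuran
Conditions: 9-(2-chlorophenyl)acridine (10 mol %), Co(dmgH)2(py)Cl (5 mol %), CH2Cl2–MeCN, 400–420 nm LED, rt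
Reagents that add atoms: none
Why: Photocatalytic dehydrodecarboxylation (proton-coupled electron transfer in the acid–acridine complex plus cobaloxime hydrogen-atom abstraction); loss of CO2 gives the benzylic C3 radical, cobalt(II) removes the weak, doubly activated C2–H, and aromatisation to the benzofuran drives the step and erases both stereocentres.

Step 13
Reactants: 20 2-[2,2-dimethyl-5-(triisopropylsilyloxy)-2H-chromen-8-yl]-5-(3-methylbut-2-enyl)-6-(triisopropylsilyloxy)benzofuran
Product: 21 kanzonol V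
Conditions: TBAF (2.4 equiv), AcOH (2.4 equiv), THF, 0 °C
Reagents that add atoms: none
Why: Fluoride desilylation of aryl silyl ethers, buffered with acetic acid so that the ortho-prenylphenol and the chromene meet neither strong base nor strong acid.

**Compound list**
1 | 2',4'-dihydroxyacetophenone | CC(=O)c1ccc(O)cc1O | starting material
2 | 5'-bromo-2',4'-dihydroxyacetophenone | CC(=O)c1cc(Br)c(O)cc1O | intermediate
3 | prenylboronic acid pinacol ester | CC(C)=CCB1OC(C)(C)C(C)(C)O1 | starting material
4 | 2',4'-dihydroxy-5'-(3-methylbut-2-enyl)acetophenone | CC(=O)c1cc(CC=C(C)C)c(O)cc1O | intermediate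
5 | 1-[2-hydroxy-5-(3-methylbut-2-enyl)-4-(triisopropylsilyloxy)phenyl]ethanone | CC(=O)c1cc(CC=C(C)C)c(O[Si](C(C)C)(C(C)C)C(C)C)cc1O | intermediate
6 | 1-[2-hydroxy-5-(3-methylbut-2-enyl)-4-(triisopropylsilyloxy)phenyl]-3-phenylpropane-1,3-dione (keto–enol mixture) | O=C(CC(=O)c1ccccc1)c1cc(CC=C(C)C)c(O[Si](C(C)C)(C(C)C)C(C)C)cc1O | intermediate
7 | 2,4-dihydroxybenzaldehyde | O=Cc1ccc(O)cc1O | starting material
8 | 2-hydroxy-4-(triisopropylsilyloxy)benzaldehyde | O=Cc1ccc(O[Si](C(C)C)(C(C)C)C(C)C)cc1O | intermediate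
9 | 3-chloro-3-methylbut-1-yne | C#CC(C)(C)Cl | starting material
10 | 2-(2-methylbut-3-yn-2-yloxy)-4-(triisopropylsilyloxy)benzaldehyde | O=Cc1ccc(O[Si](C(C)C)(C(C)C)C(C)C)cc1OC(C)(C)C#C | intermediate
11 | 2-hydroxy-3-(3-methylbuta-1,2-dienyl)-4-(triisopropylsilyloxy)benzaldehyde (not isolated) | O=Cc1ccc(O[Si](C(C)C)(C(C)C)C(C)C)c(C=C=C(C)C)c1O | intermediate
12 | 2,2-dimethyl-5-(triisopropylsilyloxy)-2H-chromene-8-carbaldehyde | O=Cc1ccc(O[Si](C(C)C)(C(C)C)C(C)C)c2c1OC(C)(C)C=C2 | intermediate
13 | 2-{[2,2-dimethyl-5-(triisopropylsilyloxy)-2H-chromen-8-yl]methylidene}-1-[2-hydroxy-5-(3-methylbut-2-enyl)-4-(triisopropylsilyloxy)phenyl]-3-phenylpropane-1,3-dione (E/Z undefined, not isolated) | O=C(c1ccccc1)C(=Cc1ccc(O[Si](C(C)C)(C(C)C)C(C)C)c2c1OC(C)(C)C=C2)C(=O)c1cc(CC=C(C)C)c(O[Si](C(C)C)(C(C)C)C(C)C)cc1O | intermediate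
14 | rac-3-benzoyl-2-[2,2-dimethyl-5-(triisopropylsilyloxy)-2H-chromen-8-yl]-6-(3-methylbut-2-enyl)-7-(triisopropylsilyloxy)chroman-4-one (racemic, diastereomer/enol mixture) | CC(C)=CCc1cc2C(=O)C(C(=O)c3ccccc3)C(Oc2cc1O[Si](C(C)C)(C(C)C)C(C)C)c1ccc(O[Si](C(C)C)(C(C)C)C(C)C)c2c1OC(C)(C)C=C2 | intermediate
15 | rac-3-diazo-2-[2,2-dimethyl-5-(triisopropylsilyloxy)-2H-chromen-8-yl]-6-(3-methylbut-2-enyl)-7-(triisopropylsilyloxy)chroman-4-one (racemic) | CC(C)=CCc1cc2C(=O)C(=[N+]=[N-])C(Oc2cc1O[Si](C(C)C)(C(C)C)C(C)C)c1ccc(O[Si](C(C)C)(C(C)C)C(C)C)c2c1OC(C)(C)C=C2 | intermediate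
16 | rac-2-[2,2-dimethyl-5-(triisopropylsilyloxy)-2H-chromen-8-yl]-3-(oxomethylidene)-5-(3-methylbut-2-enyl)-6-(triisopropylsilyloxy)-2,3-dihydrobenzofuran (ketene, not isolated) | O=C=C1c2cc(CC=C(C)C)c(O[Si](C(C)C)(C(C)C)C(C)C)cc2OC1c1ccc(O[Si](C(C)C)(C(C)C)C(C)C)c2c1OC(C)(C)C=C2 | intermediate
17 | methyl rac-2-[2,2-dimethyl-5-(triisopropylsilyloxy)-2H-chromen-8-yl]-5-(3-methylbut-2-enyl)-6-(triisopropylsilyloxy)-2,3-dihydrobenzofuran-3-carboxylate (racemic cis/trans mixture) | COC(=O)C1c2cc(CC=C(C)C)c(O[Si](C(C)C)(C(C)C)C(C)C)cc2OC1c1ccc(O[Si](C(C)C)(C(C)C)C(C)C)c2c1OC(C)(C)C=C2 | intermediate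
18 | trimethylstannyl ester of acid 19 (not isolated) | C[Sn](C)(C)OC(=O)C1c2cc(CC=C(C)C)c(O[Si](C(C)C)(C(C)C)C(C)C)cc2OC1c1ccc(O[Si](C(C)C)(C(C)C)C(C)C)c2c1OC(C)(C)C=C2 | intermediate
19 | rac-2-[2,2-dimethyl-5-(triisopropylsilyloxy)-2H-chromen-8-yl]-5-(3-methylbut-2-enyl)-6-(triisopropylsilyloxy)-2,3-dihydrobenzofuran-3-carboxylic acid (racemic cis/trans mixture) | OC(=O)C1c2cc(CC=C(C)C)c(O[Si](C(C)C)(C(C)C)C(C)C)cc2OC1c1ccc(O[Si](C(C)C)(C(C)C)C(C)C)c2c1OC(C)(C)C=C2 | intermediate
20 | 2-[2,2-dimethyl-5-(triisopropylsilyloxy)-2H-chromen-8-yl]-5-(3-methylbut-2-enyl)-6-(triisopropylsilyloxy)benzofuran | CC(C)=CCc1cc2cc(-c3ccc(O[Si](C(C)C)(C(C)C)C(C)C)c4c3OC(C)(C)C=C4)oc2cc1O[Si](C(C)C)(C(C)C)C(C)C | intermediate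
21 | kanzonol V, 8-[6-hydroxy-5-(3-methylbut-2-enyl)benzofuran-2-yl]-2,2-dimethyl-2H-chromen-5-ol (achiral) | CC(C)=CCc1cc2cc(-c3ccc(O)c4c3OC(C)(C)C=C4)oc2cc1O | target

Total step count: 13. Longest linear sequence: 10 steps (1–4, then 8–13). Steps 5–7 form the convergent ring-B branch.

**Steps most likely to fail**

Step 10. If nitrogen loss is not fully concerted, hydride migration from C2 to the carbene centre or O–H insertion of methanol may outrun the aryl shift. The fallback drives the same shift of C4a from C4 to C3 oxidatively, without a diazo group.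
- It sets out from 5 and 12. The dilithio derivative of 5 (LiHMDS, THF, −78 °C) adds to 12 to give the β-hydroxy ketone F1.
- Intramolecular Mitsunobu etherification (PPh3, DIAD, THF, 0 °C) closes the flavanone F2.
- PhI(OAc)2 with catalytic H2SO4 in trimethyl orthoformate (the hypervalent-iodine ring contraction of flavanones) should convert F2 into ester 17, where the route is rejoined.
- The two alkenes would have to tolerate the iodine(III) reagent.

Step 9. Three processes may erode the diazo transfer: slow attack of the hindered tertiary enolate on the azide, base-induced reversible ring opening, and cleavage at the wrong carbonyl group. The fallback installs the diazo group before the halves are joined, and it also bypasses step 8.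
- It sets out from 5. This is trifluoroacetylated as its dianion (LiHMDS, CF3CO2CH2CF3, THF, −78 °C) to the trifluoroacetyl diketone F3.
- Crude F3 is treated with MsN3, Et3N and water in MeCN (detrifluoroacetylative diazo transfer) to give the diazomethyl ketone F4.
- The dianion of F4 (LDA, THF, −78 °C) adds to aldehyde 12 to give the diazo aldol adduct F5.
- F5 is closed by a Mitsunobu etherification. The PPh3–DIAD betaine is preformed with a slight excess of DIAD, so that no free phosphine meets the diazo group. This returns to the route at 15.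

Step 12. The electron-rich arenes may quench the excited photocatalyst, the C2–O1 bond may fragment at the radical stage, or cobalt hydride may isomerise the prenyl double bond. The fallback aromatises first and removes the carboxyl carbon afterwards by an ionic path.
- It sets out from 17. DDQ (dioxane, 60 °C) dehydrogenates it to the methyl benzofuran-3-carboxylate F6.
- KOSiMe3 (THF, rt, then dilute acid) cleaves the ester, which can no longer ring-open, to the benzofuran-3-carboxylic acid F7.
- Silver-catalysed protodecarboxylation (Ag2CO3 cat., AcOH, DMSO, 120 °C) returns to the route at 20.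

**Further compounds**
F1 | step 10 | rac-3-[2,2-dimethyl-5-(triisopropylsilyloxy)-2H-chromen-8-yl]-3-hydroxy-1-[2-hydroxy-5-(3-methylbut-2-enyl)-4-(triisopropylsilyloxy)phenyl]propan-1-one | CC(C)=CCc1cc(C(=O)CC(O)c2ccc(O[Si](C(C)C)(C(C)C)C(C)C)c3c2OC(C)(C)C=C3)c(O)cc1O[Si](C(C)C)(C(C)C)C(C)C
F2 | step 10 | rac-2-[2,2-dimethyl-5-(triisopropylsilyloxy)-2H-chromen-8-yl]-6-(3-methylbut-2-enyl)-7-(triisopropylsilyloxy)chroman-4-one | CC(C)=CCc1cc2C(=O)CC(Oc2cc1O[Si](C(C)C)(C(C)C)C(C)C)c1ccc(O[Si](C(C)C)(C(C)C)C(C)C)c2c1OC(C)(C)C=C2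
F3 | step 9 | 4,4,4-trifluoro-1-[2-hydroxy-5-(3-methylbut-2-enyl)-4-(triisopropylsilyloxy)phenyl]butane-1,3-dione | O=C(CC(=O)C(F)(F)F)c1cc(CC=C(C)C)c(O[Si](C(C)C)(C(C)C)C(C)C)cc1O
F4 | step 9 | 2-diazo-1-[2-hydroxy-5-(3-methylbut-2-enyl)-4-(triisopropylsilyloxy)phenyl]ethanone | [N-]=[N+]=CC(=O)c1cc(CC=C(C)C)c(O[Si](C(C)C)(C(C)C)C(C)C)cc1O
F5 | step 9 | rac-2-diazo-3-[2,2-dimethyl-5-(triisopropylsilyloxy)-2H-chromen-8-yl]-3-hydroxy-1-[2-hydroxy-5-(3-methylbut-2-enyl)-4-(triisopropylsilyloxy)phenyl]propan-1-one | CC(C)=CCc1cc(C(=O)C(=[N+]=[N-])C(O)c2ccc(O[Si](C(C)C)(C(C)C)C(C)C)c3c2OC(C)(C)C=C3)c(O)cc1O[Si](C(C)C)(C(C)C)C(C)C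
F6 | step 12 | methyl 2-[2,2-dimethyl-5-(triisopropylsilyloxy)-2H-chromen-8-yl]-5-(3-methylbut-2-enyl)-6-(triisopropylsilyloxy)benzofuran-3-carboxylate | COC(=O)c1c(-c2ccc(O[Si](C(C)C)(C(C)C)C(C)C)c3c2OC(C)(C)C=C3)oc2cc(O[Si](C(C)C)(C(C)C)C(C)C)c(CC=C(C)C)cc12
F7 | step 12 | 2-[2,2-dimethyl-5-(triisopropylsilyloxy)-2H-chromen-8-yl]-5-(3-methylbut-2-enyl)-6-(triisopropylsilyloxy)benzofuran-3-carboxylic acid | OC(=O)c1c(-c2ccc(O[Si](C(C)C)(C(C)C)C(C)C)c3c2OC(C)(C)C=C3)oc2cc(O[Si](C(C)C)(C(C)C)C(C)C)c(CC=C(C)C)cc12
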